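## Retrosynthetic overview

1. Last bonds: acidolysis of a tert-butyl ester and a PMB ether; the ester link comes from opening the spiro-epoxide of fragment A (bicyclic epoxy lactone) with the carboxylate of fragment B, which also frees the tertiary alcohol.
2. Fragment A: oxepinone ring by ring-closing metathesis; epoxide by hydroxyl-directed epoxidation; cis C-1/C-2 by conjugate vinylation and kinetic protonation of a cross-conjugated dienoate.
3. Fragment B: vinyl cuprate addition with enol triflate trapping, Lemieux–Johnson cleavage, oxa-Michael/HWE olefination, Stille hydroxymethylation.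
4. Both six-membered carbocycles come from one batch of (S)-cryptone, made by organocatalytic Michael addition and aldol condensation.
5. Ring order: cyclohexenone (both halves), then the oxirane, then the seven-membered lactone; the fragment union forms no ring.

Assumption: enantiopure (S)-cryptone is not treated as a catalogue item and is made in step 1; 13, 19, Bu3SnCH2OH and the Comins triflimide are taken as commercial.

## Route

Step 1
Reactants: 1 3-methylbutanal; 2 but-3-en-2-one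
Product: 4 (4S)-4-(propan-2-yl)cyclohex-2-en-1-one [(S)-cryptone], via keto aldehyde 3 (not isolated)
Conditions: (S)-2-[methoxy(diphenyl)methyl]pyrrolidine (5 mol%), ethyl 3,4-dihydroxybenzoate (20 mol%), neat, 4 °C; then LiOH, iPrOH, rt
Reagents that add atoms: none
Why: Enamine-catalysed Michael addition (the diarylmethyl group shields one enamine face, giving the 2S aldehyde) followed by intramolecular aldol condensation closes the cyclohexenone.

Step 2
Reactants: 4 (S)-cryptone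
Product: 5 (4S)-2-iodo-4-(propan-2-yl)cyclohex-2-en-1-one
Conditions: I2, pyridine, CH2Cl2, 0 °C to rt
Reagents that add atoms: iodine, II
Why: Pyridine-mediated alpha-iodination of the enone (Johnson iodination: conjugate addition, enolate iodination, elimination) leaves C-4 untouched.

Step 3
Reactants: 5 iodoenone
Product: 6 (3S)-1-iodo-6-methylidene-3-(propan-2-yl)cyclohex-1-ene
Conditions: Ph3PCH3Br, KOtBu, THF, 0 °C; then 5, −78 to 0 °C
Reagents that add atoms: methyltriphenylphosphonium bromide, C[P+](c1ccccc1)(c1ccccc1)c1ccccc1.[Br-]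
Why: Wittig methylenation of the ketone by 1,2-addition of the ylide gives the 2-iodo-1,3-diene.

Step 4
Reactants: 6 iododiene
Product: 7 methyl (3S)-6-methylidene-3-(propan-2-yl)cyclohex-1-ene-1-carboxylate
Conditions: Pd(OAc)2 (5 mol%), PPh3, CO (1 atm), MeOH, Et3N, DMF, 50 °C
Reagents that add atoms: carbon monoxide, [C-]#[O+]; methanol, CO
Why: Palladium-catalysed alkoxycarbonylation of the alkenyl iodide (oxidative addition, CO insertion, methanolysis) installs the future lactone carbonyl carbon.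

Step 5
Reactants: 7 dienoate
Product: 9 methyl (1S,2S,3S)-2-ethenyl-6-methylidene-3-(propan-2-yl)cyclohexane-1-carboxylate, via silyl ketene acetal 8 (not isolated)
Conditions: CH2=CHMgBr, CuBr·SMe2 (10 mol%), Me3SiCl, THF, −78 to −40 °C; then 1 M HCl, −40 to 0 °C
Reagents that add atoms: vinylmagnesium bromide, C=C[Mg]Br; chlorotrimethylsilane, C[Si](C)(C)Cl (its silicon is carried only by 8)
Why: Copper-catalysed, Me3SiCl-accelerated conjugate addition puts vinyl anti to the isopropyl group, and kinetic alpha-protonation of the dienyl ketene acetal anti to that vinyl group (held pseudo-axial by A(1,3) strain) places the ester cis to vinyl.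

Step 6
Reactants: 9 cis ester
Product: 10 [(1S,2S,3S)-2-ethenyl-6-methylidene-3-(propan-2-yl)cyclohexyl]methanol
Conditions: LiAlH4, Et2O, 0 °C
Reagents that add atoms: none
Why: Hydride reduction of the ester to the primary alcohol touches no stereocentre and gives the directing group for the next step.

Step 7
Reactants: 10 homoallylic alcohol
Product: 11 [(3R,4R,5S,6S)-5-ethenyl-6-(propan-2-yl)-1-oxaspiro[2.5]octan-4-yl]methanol
Conditions: VO(acac)2 (5 mol%), tBuOOH, CH2Cl2, 0 °C to rt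
Reagents that add atoms: tert-butyl hydroperoxide, CC(C)(C)OO
Why: Vanadium-catalysed hydroxyl-directed epoxidation delivers oxygen from the face carrying the axial CH2OH to the electron-rich 1,1-disubstituted alkene only, so the epoxide oxygen is cis to that arm and the vinyl group is untouched.

Step 8
Reactants: 11 epoxy alcohol
Product: 12 (3R,4S,5S,6S)-5-ethenyl-6-(propan-2-yl)-1-oxaspiro[2.5]octane-4-carboxylic acid
Conditions: TEMPO (10 mol%), NaClO2, NaOCl (2 mol%), MeCN, pH 6.7 phosphate buffer, 35 °C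
Reagents that add atoms: sodium chlorite, [Na+].[O-]Cl=O
Why: TEMPO/chlorite oxidation takes the primary alcohol to the acid near neutral pH, so the epoxide and the alpha centre survive.

Step 9
Reactants: 12 epoxy acid; 13 tert-butyl 2-(bromomethyl)prop-2-enoate
Product: 14 2-(tert-butoxycarbonyl)prop-2-en-1-yl (3R,4S,5S,6S)-5-ethenyl-6-(propan-2-yl)-1-oxaspiro[2.5]octane-4-carboxylate
Conditions: KHCO3, DMF, 0 °C to rt
Reagents that add atoms: none
Why: Carboxylate O-alkylation by the activated allylic bromide (SN2 or SN2', same product) under bicarbonate avoids beta-elimination of the epoxy ester.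

Step 10
Reactants: 14 triene ester
Product: 15 tert-butyl (5aR,6S,9R,9aS)-1-oxo-6-(propan-2-yl)-3,5a,6,7,8,9a-hexahydro-1H-spiro[2-benzoxepine-9,2'-oxirane]-4-carboxylate
Conditions: second-generation Hoveyda–Grubbs catalyst, RuCl2(H2IMes)(=CH-C6H4-2-OiPr) (5 mol%), toluene (0.005 M), 80 °C
Reagents that add atoms: none
Why: Ring-closing metathesis between the vinyl group and the acrylate methylene forms the seven-membered unsaturated lactone, the ring fixing the alkene geometry and the cis arms favouring closure.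

Step 11
Reactants: 4 (S)-cryptone
Product: 17 (3S,4S)-3-ethenyl-4-(propan-2-yl)cyclohex-1-en-1-yl trifluoromethanesulfonate, via magnesium enolate 16 (not isolated)
Conditions: CH2=CHMgBr, CuBr·SMe2 (10 mol%), THF, −78 °C; then N-(5-chloro-2-pyridyl)triflimide, −78 °C to rt
Reagents that add atoms: vinylmagnesium bromide, C=C[Mg]Br; N-(5-chloropyridin-2-yl)-1,1,1-trifluoro-N-(trifluoromethanesulfonyl)methanesulfonamide, O=S(=O)(N(c1ccc(Cl)cn1)S(=O)(=O)C(F)(F)F)C(F)(F)F
Why: Copper-catalysed conjugate addition occurs anti to the isopropyl group and O-triflation of the regiodefined enolate (Comins reagent) fixes the ring alkene position.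

Step 12
Reactants: 17 dienyl triflate
Product: 18 (3S,4S)-3-formyl-4-(propan-2-yl)cyclohex-1-en-1-yl trifluoromethanesulfonate
Conditions: OsO4 (2 mol%), NaIO4, 2,6-lutidine, dioxane/H2O (3:1), rt
Reagents that add atoms: sodium periodate, [Na+].[O-]I(=O)(=O)=O; osmium tetroxide (catalytic oxygen carrier), O=[Os](=O)(=O)=O
Why: Lemieux–Johnson cleavage: OsO4 dihydroxylates only the vinyl group (the enol triflate alkene is deactivated) and periodate cleaves the diol.

Step 13
Reactants: 18 aldehyde; 19 ethyl 2-(diethoxyphosphoryl)prop-2-enoate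
Product: 21 ethyl (2E)-2-{[(4-methoxyphenyl)methoxy]methyl}-3-[(1R,6S)-6-(propan-2-yl)-3-(trifluoromethanesulfonyloxy)cyclohex-2-en-1-yl]prop-2-enoate, via sodium phosphonate carbanion 20 (not isolated)
Conditions: 4-methoxybenzyl alcohol, NaH, THF, 0 °C; 19, 0 °C; then 18, −20 °C to rt
Reagents that add atoms: 4-methoxybenzyl alcohol, COc1ccc(CO)cc1; sodium hydride, [Na+].[H-] (its sodium is carried only by 20)
Why: Tandem oxa-Michael addition and Horner–Wadsworth–Emmons olefination gives the trisubstituted enoate, E favoured because the ester sits trans to the bulky ring substituent.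

Step 14
Reactants: 21 enol triflate
Product: 22 ethyl (2E)-3-[(1S,6S)-3-(hydroxymethyl)-6-(propan-2-yl)cyclohex-2-en-1-yl]-2-{[(4-methoxyphenyl)methoxy]methyl}prop-2-enoate
Conditions: Bu3SnCH2OH, Pd(PPh3)4 (10 mol%), LiCl, 1,4-dioxane, 100 °C
Reagents that add atoms: (tributylstannyl)methanol, CCCC[Sn](CCCC)(CCCC)CO
Why: Stille coupling of the enol triflate with the hydroxymethyl stannane installs the allylic CH2OH without moving the ring alkene.

Step 15
Reactants: 22 ethyl ester
Product: 23 (2E)-3-[(1S,6S)-3-(hydroxymethyl)-6-(propan-2-yl)cyclohex-2-en-1-yl]-2-{[(4-methoxyphenyl)methoxy]methyl}prop-2-enoic acid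
Conditions: LiOH, THF/H2O, rt; then 1 M HCl
Reagents that add atoms: lithium hydroxide, [Li+].[OH-]
Why: Saponification of the conjugated ethyl ester, with no epimerisable centre alpha to a carbonyl.

Step 16
Reactants: 15 epoxy lactone; 23 acid
Product: 24 tert-butyl (5aR,6S,9R,9aS)-9-hydroxy-9-({[(2E)-3-[(1S,6S)-3-(hydroxymethyl)-6-(propan-2-yl)cyclohex-2-en-1-yl]-2-{[(4-methoxyphenyl)methoxy]methyl}prop-2-enoyl]oxy}methyl)-1-oxo-6-(propan-2-yl)-1,3,5a,6,7,8,9,9a-octahydro-2-benzoxepine-4-carboxylate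
Conditions: 23 (1.5 equiv), Cs2CO3 (0.3 equiv), DMF, 60 °C
Reagents that add atoms: none
Why: SN2 opening of the spiro-epoxide at its CH2 terminus by the carboxylate (base-catalytic, excess acid reprotonates the alkoxide) forms the ester and frees the tertiary alcohol with retention at the quaternary carbon.

Step 17
Reactants: 24 protected target
Product: 25 CNP0361406.4
Conditions: CF3CO2H/CH2Cl2 (1:4), anisole, 0 °C to rt; then NaHCO3 (aq)/MeOH, acidify to pH 3
Reagents that add atoms: none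
Why: Acidolysis removes the tert-butyl ester as isobutene and the 4-methoxybenzyl ether as a benzylic cation trapped by anisole (Friedel–Crafts), while lactone, enoate ester and tertiary alcohol are acid-stable.

## Compound list

1 | 3-methylbutanal | CC(C)CC=O | starting material
2 | but-3-en-2-one | C=CC(C)=O | starting material
3 | (2S)-5-oxo-2-(propan-2-yl)hexanal | CC(=O)CC[C@H](C=O)C(C)C | intermediate
4 | (4S)-4-(propan-2-yl)cyclohex-2-en-1-one | C1=CC(=O)CC[C@H]1C(C)C | intermediate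
5 | (4S)-2-iodo-4-(propan-2-yl)cyclohex-2-en-1-one | C1=C(I)C(=O)CC[C@H]1C(C)C | intermediate
6 | (3S)-1-iodo-6-methylidene-3-(propan-2-yl)cyclohex-1-ene | C1=C(I)C(=C)CC[C@H]1C(C)C | intermediate
7 | methyl (3S)-6-methylidene-3-(propan-2-yl)cyclohex-1-ene-1-carboxylate | C1=C(C(=O)OC)C(=C)CC[C@H]1C(C)C | intermediate
8 | {[(2S,3S)-2-ethenyl-6-methylidene-3-(propan-2-yl)cyclohexylidene](methoxy)methoxy}trimethylsilane | CC(C)[C@@H]1CCC(=C)C(=C(OC)O[Si](C)(C)C)[C@H]1C=C | intermediate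
9 | methyl (1S,2S,3S)-2-ethenyl-6-methylidene-3-(propan-2-yl)cyclohexane-1-carboxylate | CC(C)[C@@H]1CCC(=C)[C@@H](C(=O)OC)[C@H]1C=C | intermediate
10 | [(1S,2S,3S)-2-ethenyl-6-methylidene-3-(propan-2-yl)cyclohexyl]methanol | CC(C)[C@@H]1CCC(=C)[C@@H](CO)[C@H]1C=C | intermediate
11 | [(3R,4R,5S,6S)-5-ethenyl-6-(propan-2-yl)-1-oxaspiro[2.5]octan-4-yl]methanol | CC(C)[C@@H]1CC[C@]2(CO2)[C@@H](CO)[C@H]1C=C | intermediate
12 | (3R,4S,5S,6S)-5-ethenyl-6-(propan-2-yl)-1-oxaspiro[2.5]octane-4-carboxylic acid | CC(C)[C@@H]1CC[C@]2(CO2)[C@@H](C(=O)O)[C@H]1C=C | intermediate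
13 | tert-butyl 2-(bromomethyl)prop-2-enoate | C=C(CBr)C(=O)OC(C)(C)C | starting material
14 | 2-(tert-butoxycarbonyl)prop-2-en-1-yl (3R,4S,5S,6S)-5-ethenyl-6-(propan-2-yl)-1-oxaspiro[2.5]octane-4-carboxylate | CC(C)[C@@H]1CC[C@]2(CO2)[C@@H](C(=O)OCC(=C)C(=O)OC(C)(C)C)[C@H]1C=C | intermediate
15 | tert-butyl (5aR,6S,9R,9aS)-1-oxo-6-(propan-2-yl)-3,5a,6,7,8,9a-hexahydro-1H-spiro[2-benzoxepine-9,2'-oxirane]-4-carboxylate | CC(C)[C@@H]1CC[C@]3(CO3)[C@H]2C(=O)OCC(C(=O)OC(C)(C)C)=C[C@@H]12 | intermediate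
16 | bromomagnesium (3S,4S)-3-ethenyl-4-(propan-2-yl)cyclohex-1-en-1-olate | C=C[C@@H]1C=C(O[Mg]Br)CC[C@H]1C(C)C | intermediate
17 | (3S,4S)-3-ethenyl-4-(propan-2-yl)cyclohex-1-en-1-yl trifluoromethanesulfonate | C=C[C@@H]1C=C(OS(=O)(=O)C(F)(F)F)CC[C@H]1C(C)C | intermediate
18 | (3S,4S)-3-formyl-4-(propan-2-yl)cyclohex-1-en-1-yl trifluoromethanesulfonate | O=C[C@@H]1C=C(OS(=O)(=O)C(F)(F)F)CC[C@H]1C(C)C | intermediate
19 | ethyl 2-(diethoxyphosphoryl)prop-2-enoate | C=C(C(=O)OCC)P(=O)(OCC)OCC | starting material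
20 | sodium salt of the carbanion of ethyl 2-(diethoxyphosphoryl)-3-[(4-methoxyphenyl)methoxy]propanoate | CCOC(=O)[C-](COCc1ccc(OC)cc1)P(=O)(OCC)OCC.[Na+] | intermediate
21 | ethyl (2E)-2-{[(4-methoxyphenyl)methoxy]methyl}-3-[(1R,6S)-6-(propan-2-yl)-3-(trifluoromethanesulfonyloxy)cyclohex-2-en-1-yl]prop-2-enoate | CCOC(=O)/C(=C/[C@@H]1C=C(OS(=O)(=O)C(F)(F)F)CC[C@H]1C(C)C)COCc2ccc(OC)cc2 | intermediate
22 | ethyl (2E)-3-[(1S,6S)-3-(hydroxymethyl)-6-(propan-2-yl)cyclohex-2-en-1-yl]-2-{[(4-methoxyphenyl)methoxy]methyl}prop-2-enoate | CCOC(=O)/C(=C/[C@@H]1C=C(CO)CC[C@H]1C(C)C)COCc2ccc(OC)cc2 | intermediate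
23 | (2E)-3-[(1S,6S)-3-(hydroxymethyl)-6-(propan-2-yl)cyclohex-2-en-1-yl]-2-{[(4-methoxyphenyl)methoxy]methyl}prop-2-enoic acid | OC(=O)/C(=C/[C@@H]1C=C(CO)CC[C@H]1C(C)C)COCc2ccc(OC)cc2 | intermediate
24 | tert-butyl ester, side-chain PMB ether of the target (full name in step 16) | CC(C)[C@@H]1CC[C@](O)(COC(=O)/C(=C/[C@@H]3C=C(CO)CC[C@H]3C(C)C)COCc3ccc(OC)cc3)[C@H]2C(=O)OCC(C(=O)OC(C)(C)C)=C[C@@H]12 | intermediate
25 | (5aR,6S,9R,9aS)-9-hydroxy-9-({[(2E)-2-(hydroxymethyl)-3-[(1S,6S)-3-(hydroxymethyl)-6-(propan-2-yl)cyclohex-2-en-1-yl]prop-2-enoyl]oxy}methyl)-1-oxo-6-(propan-2-yl)-1,3,5a,6,7,8,9,9a-octahydro-2-benzoxepine-4-carboxylic acid | CC(C)[C@@H]1CC[C@](O)(COC(=O)/C(=C/[C@@H]2C=C(CO)CC[C@H]2C(C)C)CO)[C@H]2C(=O)OCC(C(=O)O)=C[C@@H]12 | target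

## Step count and risk

Total step count: 17. Longest linear sequence: 12 steps (steps 1 to 10, then 16 and 17); the fragment B branch is steps 11 to 15.

**Step 5** (conjugate vinylation and kinetic protonation on a hindered enoate). The fallback sets out from 7 and comes back at 10. iBu2AlH reduces 7 to the dienol [(3S)-6-methylidene-3-(propan-2-yl)cyclohex-1-en-1-yl]methanol F1, and MnO2 gives the dienal (3S)-6-methylidene-3-(propan-2-yl)cyclohex-1-ene-1-carbaldehyde F2, a much better cuprate acceptor. CH2=CHMgBr, CuBr·SMe2 and Me3SiCl give the trimethylsilyl dienol ether F3, and buffered hydrolysis gives the cis aldehyde (1S,2S,3S)-2-ethenyl-6-methylidene-3-(propan-2-yl)cyclohexane-1-carbaldehyde F4. Its epimerisable centre can also relax toward the cis (axial formyl) isomer favoured by A(1,3) strain. NaBH4 in the same flask then gives 10.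

**Step 13** (E/Z ratio of the oxa-Michael/HWE olefination). The fallback sets out from 18 and comes back at 21. Vinylalumination of 18 with the alane from ethyl propiolate, iBu2AlH and N-methylmorpholine N-oxide gives the Baylis–Hillman-type alcohol F5. Ac2O with catalytic Me3SiOTf acetylates it to the secondary acetate F6, which undergoes 1,3-acyloxy shift under thermodynamic control to the (E)-primary acetate F7. K2CO3 in EtOH gives the (E)-hydroxymethyl enoate F8, and 4-methoxybenzyl trichloroacetimidate with catalytic camphorsulfonic acid gives 21.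

**Step 16** (carboxylate opening of a hindered spiro-epoxide). The fallback sets out from 15 and 22 and comes back at 25. Excess CsO2CH in DMF opens 15 at CH2 to the hydroxy formate F9, and KHCO3 in MeOH gives the diol F10 with the quaternary centre untouched. Separately, tBuMe2SiCl and imidazole convert 22 to the silyl ether ester F11, and LiOH gives the silyl ether acid F12. Yamaguchi esterification (2,4,6-trichlorobenzoyl chloride, Et3N, then DMAP) of the primary hydroxyl of F10 with F12 gives the fully protected ester F13. CF3CO2H with anisole then removes the tert-butyl, PMB and silyl groups to give 25.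

## Further compounds

F1 | step 5 | [(3S)-6-methylidene-3-(propan-2-yl)cyclohex-1-en-1-yl]methanol | C1=C(CO)C(=C)CC[C@H]1C(C)C
F2 | step 5 | (3S)-6-methylidene-3-(propan-2-yl)cyclohex-1-ene-1-carbaldehyde | C1=C(C=O)C(=C)CC[C@H]1C(C)C
F3 | step 5 | {[(2S,3S)-2-ethenyl-6-methylidene-3-(propan-2-yl)cyclohexylidene]methoxy}trimethylsilane | CC(C)[C@@H]1CCC(=C)C(=CO[Si](C)(C)C)[C@H]1C=C
F4 | step 5 | (1S,2S,3S)-2-ethenyl-6-methylidene-3-(propan-2-yl)cyclohexane-1-carbaldehyde | CC(C)[C@@H]1CCC(=C)[C@@H](C=O)[C@H]1C=C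
F5 | step 13 | ethyl 2-{hydroxy[(1S,6S)-6-(propan-2-yl)-3-(trifluoromethanesulfonyloxy)cyclohex-2-en-1-yl]methyl}prop-2-enoate (carbinol epimers) | CCOC(=O)C(=C)C(O)[C@@H]1C=C(OS(=O)(=O)C(F)(F)F)CC[C@H]1C(C)C
F6 | step 13 | ethyl 2-{acetyloxy[(1S,6S)-6-(propan-2-yl)-3-(trifluoromethanesulfonyloxy)cyclohex-2-en-1-yl]methyl}prop-2-enoate | CCOC(=O)C(=C)C(OC(C)=O)[C@@H]1C=C(OS(=O)(=O)C(F)(F)F)CC[C@H]1C(C)C
F7 | step 13 | ethyl (2E)-2-[(acetyloxy)methyl]-3-[(1R,6S)-6-(propan-2-yl)-3-(trifluoromethanesulfonyloxy)cyclohex-2-en-1-yl]prop-2-enoate | CCOC(=O)/C(=C/[C@@H]1C=C(OS(=O)(=O)C(F)(F)F)CC[C@H]1C(C)C)COC(C)=O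
F8 | step 13 | ethyl (2E)-2-(hydroxymethyl)-3-[(1R,6S)-6-(propan-2-yl)-3-(trifluoromethanesulfonyloxy)cyclohex-2-en-1-yl]prop-2-enoate | CCOC(=O)/C(=C/[C@@H]1C=C(OS(=O)(=O)C(F)(F)F)CC[C@H]1C(C)C)CO
F9 | step 16 | tert-butyl (5aR,6S,9R,9aS)-9-[(formyloxy)methyl]-9-hydroxy-1-oxo-6-(propan-2-yl)-1,3,5a,6,7,8,9,9a-octahydro-2-benzoxepine-4-carboxylate | CC(C)[C@@H]1CC[C@](O)(COC=O)[C@H]2C(=O)OCC(C(=O)OC(C)(C)C)=C[C@@H]12
F10 | step 16 | tert-butyl (5aR,6S,9R,9aS)-9-hydroxy-9-(hydroxymethyl)-1-oxo-6-(propan-2-yl)-1,3,5a,6,7,8,9,9a-octahydro-2-benzoxepine-4-carboxylate | CC(C)[C@@H]1CC[C@](O)(CO)[C@H]2C(=O)OCC(C(=O)OC(C)(C)C)=C[C@@H]12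
F11 | step 16 | ethyl (2E)-3-[(1S,6S)-3-{[(tert-butyldimethylsilyl)oxy]methyl}-6-(propan-2-yl)cyclohex-2-en-1-yl]-2-{[(4-methoxyphenyl)methoxy]methyl}prop-2-enoate | CCOC(=O)/C(=C/[C@@H]1C=C(CO[Si](C)(C)C(C)(C)C)CC[C@H]1C(C)C)COCc2ccc(OC)cc2
F12 | step 16 | (2E)-3-[(1S,6S)-3-{[(tert-butyldimethylsilyl)oxy]methyl}-6-(propan-2-yl)cyclohex-2-en-1-yl]-2-{[(4-methoxyphenyl)methoxy]methyl}prop-2-enoic acid | OC(=O)/C(=C/[C@@H]1C=C(CO[Si](C)(C)C(C)(C)C)CC[C@H]1C(C)C)COCc2ccc(OC)cc2
F13 | step 16 | tert-butyldimethylsilyl ether of 24 at the ring hydroxymethyl group | CC(C)[C@@H]1CC[C@](O)(COC(=O)/C(=C/[C@@H]3C=C(CO[Si](C)(C)C(C)(C)C)CC[C@H]3C(C)C)COCc3ccc(OC)cc3)[C@H]2C(=O)OCC(C(=O)OC(C)(C)C)=C[C@@H]12
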